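**Retrosynthetic overview**
1. Key step first: all 33 carbons come from 1-naphthol 1. A hydroxyl-directed peri C–H methoxylation makes the C8–OMe bond and gives the monomer 8-methoxy-1-naphthol 2.
2. Monomer 2 is divided into a nucleophile precursor (MOM ether 3) and one shared electrophile (para-bromide 4, then its MOM ether 5).
3. Both biaryl bonds are of the same kind (C2 of one unit to C4 of the next), so each is cut to a C2-arylzinc, made by OMOM-directed lithiation, and bromide 5.
4. Order: 3 gives lithium and zinc species 6 and 7, which couple with 5 to the A–B biaryl 8. Then 8 gives 9 and 10 on ring B, which couple with 5 again to the A–B–C tris-MOM ether 11; acid gives target 12.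
5. No ring is built: ring systems A, B and C are all bought as 1.

Assumption: the SMILES has no stereodescriptor and both biaryl axes carry only one ortho substituent besides the peri C–H, so they rotate freely at room temperature; the target is treated as one achiral compound and no stereocentre is set (locants follow 1-naphthol numbering in every unit: OH or OMOM oxygen on C1, methoxy on C8).

**Route**

Step 1
Reactants: 1 naphthalen-1-ol
Product: 2 8-methoxynaphthalen-1-ol
Conditions: Pd(OAc)2 (10 mol %), 3-nitropyridine (20 mol %), CsOPiv (cesium pivalate, 30 mol %), tert-butyl peroxybenzoate (1.5 equiv), MeOH/C6F6 (1:3), 70 °C, Ar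
Reagents that add atoms: methanol (CO)
Why: Proposed new method: the O-bound divalent-palladium naphtholate of 1 can palladate only C8–H (five-membered C,O-palladacycle by carboxylate-assisted metalation; C2–H would need a four-membered ring), the perester oxidises this palladacycle to tetravalent palladium, methanol exchanges onto the metal and C8–OMe reductive elimination follows because the alternative chelate C–O elimination would give an impossible peri-fused oxete, and product 2 has no peri C–H left so it cannot react twice; the closest known reaction types are the hydroxyl-directed peri C–H arylation and alkyne annulation of 1-naphthols, the phenol-directed Pd-catalysed C–H activation/C–O cyclisation of 2-arylphenols to dibenzofurans with the same perester oxidant, and Pd-catalysed directed C–H alkoxylation in alcohol solvent with nitrogen directing groups.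

Step 2
Reactants: 2 8-methoxynaphthalen-1-ol
Product: 3 8-methoxy-1-(methoxymethoxy)naphthalene
Conditions: NaH, DMF, 0 °C; then MOMCl, 0 °C to rt
Reagents that add atoms: chloromethyl methyl ether (COCCl)
Why: Williamson-type O-alkylation of the sodium naphtholate; full deprotonation with NaH overcomes the hydrogen bond of the OH to the peri methoxy group.

Step 3
Reactants: 2 8-methoxynaphthalen-1-ol
Product: 4 4-bromo-8-methoxynaphthalen-1-ol
Conditions: NBS (1.0 equiv), MeCN, −20 °C to 0 °C, dark
Reagents that add atoms: N-bromosuccinimide (O=C1CCC(=O)N1Br)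
Why: Electrophilic aromatic bromination; the hydroxyl-bearing ring is the most activated and NBS in acetonitrile at low temperature is para-selective for 1-naphthols, so bromine enters at C4.

Step 4
Reactants: 4 4-bromo-8-methoxynaphthalen-1-ol
Product: 5 4-bromo-8-methoxy-1-(methoxymethoxy)naphthalene
Conditions: NaH, DMF, 0 °C; then MOMCl, 0 °C to rt
Reagents that add atoms: chloromethyl methyl ether (COCCl)
Why: Same Williamson-type O-alkylation as in step 2; the aryl bromide is inert to NaH and MOMCl.

Step 5
Reactants: 3 8-methoxy-1-(methoxymethoxy)naphthalene; 5 4-bromo-8-methoxy-1-(methoxymethoxy)naphthalene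
Product: 8 5,8'-dimethoxy-4,1'-bis(methoxymethoxy)-1,2'-binaphthalene, via aryllithium 6 (not isolated), via arylzinc chloride 7 (not isolated)
Conditions: n-BuLi, TMEDA, THF, 0 °C; ZnCl2, 0 °C to rt; then 5, Pd(OAc)2 (2 mol %), SPhos (4 mol %), THF, 60 °C
Reagents that add atoms: none
Why: Directed ortho-metalation (the chelating OMOM group directs lithiation to C2; the peri site is blocked and OMe is the weaker director), transmetalation to zinc and Negishi coupling, with SPhos-ligated zerovalent palladium coping with the ortho-OMOM and peri-hindered biaryl bond (ring A C2 to ring B C4).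

Step 6
Reactants: 8 5,8'-dimethoxy-4,1'-bis(methoxymethoxy)-1,2'-binaphthalene; 5 4-bromo-8-methoxy-1-(methoxymethoxy)naphthalene
Product: 11 8-methoxy-1-(methoxymethoxy)-2-[5-methoxy-4-(methoxymethoxy)naphthalen-1-yl]-4-[8-methoxy-1-(methoxymethoxy)naphthalen-2-yl]naphthalene, via aryllithium 9 (not isolated), via arylzinc chloride 10 (not isolated)
Conditions: n-BuLi, TMEDA, THF, 0 °C; ZnCl2, 0 °C to rt; then 5, Pd(OAc)2 (3 mol %), SPhos (6 mol %), THF, 65 °C
Reagents that add atoms: none
Why: Second directed ortho-metalation and Negishi coupling; in 8 only ring B still has a C–H ortho to an OMOM group (the ortho carbon of ring A is the biaryl carbon), so lithiation and the new bond go to C2 of ring B (ring B C2 to ring C C4).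

Step 7
Reactants: 11 8-methoxy-1-(methoxymethoxy)-2-[5-methoxy-4-(methoxymethoxy)naphthalen-1-yl]-4-[8-methoxy-1-(methoxymethoxy)naphthalen-2-yl]naphthalene
Product: 12 2-(4-hydroxy-5-methoxynaphthalen-1-yl)-4-(1-hydroxy-8-methoxynaphthalen-2-yl)-8-methoxynaphthalen-1-ol
Conditions: conc. HCl (3 equiv), MeOH/THF (3:1), 45 °C, Ar
Reagents that add atoms: none
Why: Acid-catalysed acetal solvolysis of the three MOM ethers, with methanol carrying the formaldehyde unit away as dimethoxymethane; aryl methyl ethers and biaryl bonds are inert and there is no stereocentre to scramble.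

**Compound list**
1 | naphthalen-1-ol (1-naphthol) | Oc1cccc2ccccc12 | starting material
2 | 8-methoxynaphthalen-1-ol | COc1cccc2cccc(O)c12 | intermediate
3 | 8-methoxy-1-(methoxymethoxy)naphthalene | COCOc1cccc2cccc(OC)c12 | intermediate
4 | 4-bromo-8-methoxynaphthalen-1-ol | COc1cccc2c(Br)ccc(O)c12 | intermediate
5 | 4-bromo-8-methoxy-1-(methoxymethoxy)naphthalene | COCOc1ccc(Br)c2cccc(OC)c12 | intermediate
6 | [8-methoxy-1-(methoxymethoxy)naphthalen-2-yl]lithium | COCOc1c([Li])ccc2cccc(OC)c12 | intermediate
7 | chloro[8-methoxy-1-(methoxymethoxy)naphthalen-2-yl]zinc | COCOc1c([Zn]Cl)ccc2cccc(OC)c12 | intermediate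
8 | 5,8'-dimethoxy-4,1'-bis(methoxymethoxy)-1,2'-binaphthalene (ring A C2 bonded to ring B C4) | COCOc1c(-c2ccc(OCOC)c3c(OC)cccc23)ccc2cccc(OC)c12 | intermediate
9 | [5,8'-dimethoxy-4,1'-bis(methoxymethoxy)-1,2'-binaphthalen-3-yl]lithium (lithium on C2 of ring B) | COCOc1c(-c2cc([Li])c(OCOC)c3c(OC)cccc23)ccc2cccc(OC)c12 | intermediate
10 | chloro[5,8'-dimethoxy-4,1'-bis(methoxymethoxy)-1,2'-binaphthalen-3-yl]zinc | COCOc1c(-c2cc([Zn]Cl)c(OCOC)c3c(OC)cccc23)ccc2cccc(OC)c12 | intermediate
11 | 8-methoxy-1-(methoxymethoxy)-2-[5-methoxy-4-(methoxymethoxy)naphthalen-1-yl]-4-[8-methoxy-1-(methoxymethoxy)naphthalen-2-yl]naphthalene (tris-MOM ether of the target) | COCOc1c(-c2cc(-c3ccc(OCOC)c4c(OC)cccc34)c(OCOC)c3c(OC)cccc23)ccc2cccc(OC)c12 | intermediate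
12 | 2-(4-hydroxy-5-methoxynaphthalen-1-yl)-4-(1-hydroxy-8-methoxynaphthalen-2-yl)-8-methoxynaphthalen-1-ol | COc1cccc2ccc(-c3cc(-c4ccc(O)c5c(OC)cccc45)c(O)c4c(OC)cccc34)c(O)c12 | target

**Totals**
Total step count: 7.
Longest linear sequence: 6 steps (1, 3, 4, 5, 6, 7); step 2 is the only branch.

**Three steps most likely to fail, each with a fallback**

Step 1, the proposed peri C–H methoxylation. The risks are oxidation or oxidative dimerisation of the free naphthol, and benzoyloxylation in place of methoxylation. The fallback uses known chemistry, sets out from 1 and comes back at 2. Compound 1 is O-methylated (MeI, K2CO3, acetone) to 1-methoxynaphthalene F1. Methoxy-directed peri-lithiation with t-BuLi in cyclohexane at rt gives (8-methoxynaphthalen-1-yl)lithium F2. Trapping with B(OMe)3 gives dimethyl (8-methoxynaphthalen-1-yl)boronate F3, and H2O2/NaOH oxidises it to 2. The C–O bond is then made by stoichiometric lithiation, borylation and oxidation, the two oxygens swap roles, and the route grows by one step.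

Step 6, the second lithiation and coupling. The risks are incomplete or misdirected lithiation of the larger substrate 8 and a biaryl bond hindered on both sides. The fallback sets out from 4, also uses 5 and the zinc reagent 7, and comes back at 11. Compound 4 is iodinated at its only free ortho position (NIS, cat. TsOH, MeCN) to 4-bromo-2-iodo-8-methoxynaphthalen-1-ol F7, which is protected (NaH, MOMCl) as 4-bromo-2-iodo-8-methoxy-1-(methoxymethoxy)naphthalene F8. Bromide 5 undergoes Br–Li exchange (n-BuLi, THF, −78 °C) to [5-methoxy-4-(methoxymethoxy)naphthalen-1-yl]lithium F9, and ZnCl2 converts it to chloro[5-methoxy-4-(methoxymethoxy)naphthalen-1-yl]zinc F10. Iodide-selective Negishi coupling of F8 with F10 (Pd(PPh3)4, THF, rt) gives 4-bromo-8-methoxy-2-[5-methoxy-4-(methoxymethoxy)naphthalen-1-yl]-1-(methoxymethoxy)naphthalene F11. Its remaining bromide is coupled with 7, made from 3 as in step 5 (Pd(OAc)2, SPhos, THF, 60 °C), to give 11. The central ring then carries both handles from the start and no lithiation of a biaryl is needed.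

Step 3, the para-bromination. The risks are bromination at C2 and dibromination of the hydrogen-bonded naphthol. The fallback sets out from 2 and comes back at 5. Compound 2 is brominated exhaustively on the phenolic ring (Br2, 2.0 equiv, CH2Cl2, 0 °C) to 2,4-dibromo-8-methoxynaphthalen-1-ol F4, which is protected (NaH, MOMCl) as 2,4-dibromo-8-methoxy-1-(methoxymethoxy)naphthalene F5. One equivalent of n-BuLi (THF, −78 °C) exchanges the bromine next to the chelating OMOM group selectively, giving [4-bromo-8-methoxy-1-(methoxymethoxy)naphthalen-2-yl]lithium F6, and a methanol quench gives 5. Regiocontrol then rests on chelation-controlled halogen–metal exchange instead of on the selectivity of the electrophilic substitution.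

Further compounds
F1 | step 1 | 1-methoxynaphthalene | COc1cccc2ccccc12
F2 | step 1 | (8-methoxynaphthalen-1-yl)lithium | COc1cccc2cccc([Li])c12
F3 | step 1 | dimethyl (8-methoxynaphthalen-1-yl)boronate | COc1cccc2cccc(B(OC)OC)c12
F4 | step 3 | 2,4-dibromo-8-methoxynaphthalen-1-ol | COc1cccc2c(Br)cc(Br)c(O)c12
F5 | step 3 | 2,4-dibromo-8-methoxy-1-(methoxymethoxy)naphthalene | COCOc1c(Br)cc(Br)c2cccc(OC)c12
F6 | step 3 | [4-bromo-8-methoxy-1-(methoxymethoxy)naphthalen-2-yl]lithium | COCOc1c([Li])cc(Br)c2cccc(OC)c12
F7 | step 6 | 4-bromo-2-iodo-8-methoxynaphthalen-1-ol | COc1cccc2c(Br)cc(I)c(O)c12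
F8 | step 6 | 4-bromo-2-iodo-8-methoxy-1-(methoxymethoxy)naphthalene | COCOc1c(I)cc(Br)c2cccc(OC)c12
F9 | step 6 | [5-methoxy-4-(methoxymethoxy)naphthalen-1-yl]lithium | COCOc1ccc([Li])c2cccc(OC)c12
F10 | step 6 | chloro[5-methoxy-4-(methoxymethoxy)naphthalen-1-yl]zinc | COCOc1ccc([Zn]Cl)c2cccc(OC)c12
F11 | step 6 | 4-bromo-8-methoxy-2-[5-methoxy-4-(methoxymethoxy)naphthalen-1-yl]-1-(methoxymethoxy)naphthalene | COCOc1c(-c2ccc(OCOC)c3c(OC)cccc23)cc(Br)c2cccc(OC)c12
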